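I read the rate first.

| setting | delta | flask |
|---|---|---|
| left-handed substrate | 0.050 M | 0.050 M |
| right-handed substrate | 0.050 M | 0.050 M |
| solid reagent | 1 equiv | 1.00 equiv |
| protic impurity | 1 mM | 1.00 mM |
| remark | the very flask that is asked about, followed so far |  |
| time |  | 12 h |

delta run (percent of the left-handed substrate and right-handed substrate together charged)

| time / min | left-handed product / % |
|---|---|
| 25.0 | 9.2 |
| 60.0 | 24.9 |
| 120 | 30.0 |
| 180 | 29.9 |
| 240 | 30.4 |
| 360 | 29.9 |
| 480 | 29.9 |

(scatter of a reading: 0.3 percentage points)

- coupling partner is single-handed; left-handed substrate and right-handed substrate are mirror images of each other, charged as a racemate, each of them at the stated concentration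
- as a solid, counted per litre of solution: solid reagent
- left-handed product that was removed still counts
- at the start none of the solid reagent is in solution
- additions bring no volume worth counting
- the handed part of coupling partner does not stay in what it makes, so the products of the two hands are mirror images too

- dusk: change nothing and wait 25 h more
- spring: at 12 h add left-handed substrate, 50.0 % of the amount charged, then wait 25 h
- autumn: at 12 h take out 90 % of the left-handed product then present, then wait 25 h

1. left-handed product, in percent of the left-handed substrate and right-handed substrate together first charged, at 12 h
2. which option adds most left-handed product ("none" when 2 percentage points or less is all one gets) (dusk / spring / autumn / none)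
3. left-handed product present, with what was taken out counted in, in percent of the left-handed substrate and right-handed substrate together first charged, after dusk
4. left-handed product present, with what was taken out counted in, in percent of the left-handed substrate and right-handed substrate together first charged, after spring

The run above is the flask itself, followed so far. Between 25.0 min and 60.0 min the left-handed product rose by 0.00449 min⁻¹ of the charge, and between 60.0 min and 120 min by 8.50 × 10⁻⁴ min⁻¹, a factor of 0.189. The readings from 120 min onward average 30.0 %.

What could slow it? Losing left-handed substrate multiplies the rate by 0.400 at that level, which leaves 0.00179 min⁻¹. At that rate the flask should have gained about 11 percentage points between 120 min and 180 min, but the readings changed by 0.1 points, less than that and within the scatter of 0.3 points. So I took a second factor to have gone to nothing, and I took it to be the solid reagent, the limiting reagent.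

That gave me a budget: the solid reagent charged less the protic impurity, 49.0 % of the substrates together. From it I read the left share of the usable reagent, the plateau divided by the budget, 0.613. On that reading I expected no option to gain more than 2 points, and I committed to 30.0 % at 12 h.

The forecast gave 30 %, 30 % after dusk, 30 % after spring and best option none, on the ground that “The abrupt stop looks like something being used up, not a gradual approach to equilibrium.”

The flask gave 30.0 % at 12 h, 30.0 % after dusk, 30.0 % after spring, and best option none. The forecast held.

    coupling partner + left-handed substrate → left-handed product (k = 2.30 M⁻¹ min⁻¹)
    coupling partner + right-handed substrate → right-handed product (k = 1.20 M⁻¹ min⁻¹)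
    solid reagent ⇌ coupling partner, rate k3*(cs3 - [coupling partner]) while solid is left; crystals form when [coupling partner] > cs3 (solubility = 28.0 mM, k = 0.0340 min⁻¹)
    coupling partner + protic impurity → quenched reagent (k = 12.0 M⁻¹ min⁻¹)

At 720 min this flask held 30.0 % left-handed and 19.0 % right-handed product, together 49.0 % against the budget of 49.0 %, with 0 % of the solid reagent's charge remaining. On these two amounts the left share comes out at 0.612. The neighbour charged with 0.600 equiv of solid reagent has a budget of 29.0 %, and the left share turns that into 17.8 %. That neighbour held 18.4 % left-handed product at 720 min, with 63 % of its left-handed substrate unbound and 0 % of its solid reagent remaining.

(The runs are simulated with made-up constants; noise was put on by code.)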